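**Plan**

- With the ring numbered C1(=O), C2(OH), C3(docosyl), C4(=O), C5(OMe), C6(H), the C2 hydroxyl is traced back to an epoxide on C2=C3 and the C4 oxygen to an acetyl group on a benzene ring.
- That benzene ring is cut at C2–C3 and C4–C5. The segment C5–C6–C1–C2, with oxygen on C5 and C1, is a 1,3-dimethoxycyclohexa-1,3-diene whose CH2–CH2 unit leaves as ethylene, and C3–C4 are the alkyne carbons of a docosyl methyl ynone.
- Forward: Birch reduction gives the diene precursor; the C22 chain is joined to acetylide and the alkyne is acetylated; the only ring arises in the cycloaddition/ethylene-loss step.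
- Then aryl migration turns the acetyl group into the C4 oxygen, cerium(IV) gives the 5-methoxy-1,4-quinone, and epoxidation/isomerisation places the C2 hydroxyl.
- Stereochemistry: the target has none; the bridgehead and epoxide centres met on the way are racemic and are destroyed.

Key step: step 4

Assumption: the target has no stereocentre and no stereogenic double bond, so the structure as drawn is its only stereoisomer; ring positions are cited throughout with the numbering C1–C6 defined above.

**Route**

Step 1
Reactants: 1 1,3-dimethoxybenzene
Product: 2 1,5-dimethoxycyclohexa-1,4-diene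
Conditions: Li, t-BuOH, NH3(l)–THF, −78 → −33 °C; then H2O (base-washed, acid-free work-up; used crude)
Reagents that add atoms: none
Why: Birch reduction, in which the radical anion of the resorcinol diether is protonated at C2 and C5 so that both methoxy groups stay on double bonds, should give the unconjugated bis(enol ether), which an acid-free work-up keeps from hydrolysing.

Step 2
Reactants: 3 1-bromodocosane, 4 lithium acetylide–ethylenediamine complex
Product: 5 tetracos-1-yne
Conditions: DMSO–THF, 15 °C → rt, then 40 °C
Reagents that add atoms: none
Why: SN2 alkylation of an acetylide by an unhindered primary bromide in a dipolar aprotic medium is a standard route to terminal alkynes, with excess acetylide suppressing double alkylation and THF keeping the C22 bromide in solution.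

Step 3
Reactants: 5 tetracos-1-yne, 6 N-methoxy-N-methylacetamide
Product: 8 hexacos-3-yn-2-one, via lithium tetracos-1-yn-1-ide 7 (not isolated)
Conditions: n-BuLi, THF, 0 °C; then 6, 0 °C → rt; 1 M HCl
Reagents that add atoms: none
Why: Weinreb ketone synthesis, in which the lithium acetylide adds once to the N-methoxy-N-methylamide because the chelated tetrahedral adduct persists until the acidic quench, so the ynone should form without over-addition.

Step 4
Reactants: 2 1,5-dimethoxycyclohexa-1,4-diene, 8 hexacos-3-yn-2-one
Product: 11 1-(2-docosyl-4,6-dimethoxyphenyl)ethan-1-one, via 1,3-dimethoxycyclohexa-1,3-diene 9 (not isolated), via 1-(3-docosyl-1,5-dimethoxybicyclo[2.2.2]octa-2,5-dien-2-yl)ethan-1-one 10 (not isolated)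
Conditions: 2 (2.5 equiv), cat. dichloromaleic anhydride, neat, sealed tube, 110 °C then 190 °C
Reagents that add atoms: none
Why: The acid trace moves one double bond of 2 into conjugation, the resulting diene 9 is trapped by the ynone in a concerted normal-demand [4+2] cycloaddition that forms C2–C3 and C4–C5 and gives the bicyclo[2.2.2]octadiene 10, and at the higher temperature 10 undergoes a retro-[4+2] that expels its CH2–CH2 bridge as ethylene and leaves the benzene ring. The closest known reaction type is the Alder–Rickert reaction of alkoxycyclohexadienes with acetylenic esters and ketones. The one ring that is built, the six-membered carbocycle C1–C6, is closed by intermolecular cycloaddition with both σ bonds formed in the same step, not by cyclisation of a chain. No stereocentre remains, since the two bridgehead centres of 10 arise as a racemate with their relative configuration fixed by the bicycle and both become sp2 on aromatisation. The step needs regioselectivity, and both methoxy groups secure it by placing the largest HOMO coefficient on the unsubstituted diene terminus (future C2), which bonds to the electrophilic docosyl-bearing β-carbon of the ynone, so the acetyl group ends between docosyl and methoxy. Loss of a gas makes the sequence irreversible, and the alkyne, not the ketone C=O, is the dienophile.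

Step 5
Reactants: 11 1-(2-docosyl-4,6-dimethoxyphenyl)ethan-1-one
Product: 12 2-docosyl-4,6-dimethoxyphenyl acetate
Conditions: mCPBA, CH2Cl2, 0 °C → rt
Reagents that add atoms: 3-chloroperoxybenzoic acid (mCPBA), OOC(=O)c1cccc(Cl)c1
Why: Baeyer–Villiger oxidation, in which the electron-rich 2,4-dimethoxy-6-alkylphenyl group migrates far more readily than methyl in the Criegee adduct, while the carbonyl, twisted out of the ring plane by two ortho substituents, stays reactive, so the aryl acetate should form.

Step 6
Reactants: 12 2-docosyl-4,6-dimethoxyphenyl acetate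
Product: 13 2-docosyl-4,6-dimethoxyphenol
Conditions: K2CO3 (cat.), degassed MeOH–THF, rt, Ar; dilute acid work-up
Reagents that add atoms: none
Why: Base-catalysed transesterification of an aryl acetate is fast at room temperature because phenoxide is a good leaving group, and oxygen is excluded because the electron-rich phenolate would autoxidise.

Step 7
Reactants: 13 2-docosyl-4,6-dimethoxyphenol
Product: 14 2-docosyl-6-methoxycyclohexa-2,5-diene-1,4-dione
Conditions: CAN (2.2 equiv), MeCN–THF–H2O, 0 °C
Reagents that add atoms: water, O
Why: Cerium(IV) oxidative demethylation of a para-methoxyphenol, in which two one-electron oxidations give a phenoxonium ion, water adds at the para carbon carrying methoxy (C1) and the hemiketal loses methanol, should give the 1,4-quinone with the C5 methoxy group untouched.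

Step 8
Reactants: 14 2-docosyl-6-methoxycyclohexa-2,5-diene-1,4-dione
Product: 15 1-docosyl-3-methoxy-7-oxabicyclo[4.1.0]hept-3-ene-2,5-dione (racemic)
Conditions: t-BuOOH (in decane), DBU, CH2Cl2, 0 °C
Reagents that add atoms: tert-butyl hydroperoxide, CC(C)(C)OO
Why: Weitz–Scheffer nucleophilic epoxidation, in which the peroxide anion adds to C2 (the unsubstituted β-carbon of the enone C2=C3–C4=O) and the enolate closes onto oxygen with loss of tert-butoxide, whereas C5=C6 is a vinylogous ester and too electron-rich to compete; the two new centres form as a racemate with the cis fusion a fused oxirane must have, and both vanish in step 9.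

Step 9
Reactants: 15 1-docosyl-3-methoxy-7-oxabicyclo[4.1.0]hept-3-ene-2,5-dione
Product: 16 3-docosyl-2-hydroxy-5-methoxycyclohexa-2,5-diene-1,4-dione
Conditions: conc. H2SO4, AcOH–CH2Cl2, 0 °C → rt; then ice–water
Reagents that add atoms: none
Why: Acid-catalysed isomerisation of an epoxyquinone to a hydroxyquinone (opening of the C3–O bond with loss of the C2 proton, or the equivalent 1,2-hydride shift and enolisation) can give only one product because C2 is the only epoxide carbon bearing hydrogen, and in a water-poor medium the vinylogous methyl ester should not hydrolyse.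

**Compound list**

1 | 1,3-dimethoxybenzene | COc1cccc(OC)c1 | starting material
2 | 1,5-dimethoxycyclohexa-1,4-diene | COC1=CCC=C(OC)C1 | intermediate
3 | 1-bromodocosane | CCCCCCCCCCCCCCCCCCCCCCBr | starting material
4 | lithium acetylide–ethylenediamine complex | [Li+].[C-]#C.NCCN | starting material
5 | tetracos-1-yne | CCCCCCCCCCCCCCCCCCCCCCC#C | intermediate
6 | N-methoxy-N-methylacetamide | CON(C)C(C)=O | starting material
7 | lithium tetracos-1-yn-1-ide (not isolated) | [Li+].[C-]#CCCCCCCCCCCCCCCCCCCCCCC | intermediate
8 | hexacos-3-yn-2-one | CCCCCCCCCCCCCCCCCCCCCCC#CC(C)=O | intermediate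
9 | 1,3-dimethoxycyclohexa-1,3-diene (not isolated) | COC1=CC(OC)=CCC1 | intermediate
10 | 1-(3-docosyl-1,5-dimethoxybicyclo[2.2.2]octa-2,5-dien-2-yl)ethan-1-one (racemic, one enantiomer drawn; not isolated) | CO[C@]12CC[C@H](C(CCCCCCCCCCCCCCCCCCCCCC)=C1C(C)=O)C(OC)=C2 | intermediate
11 | 1-(2-docosyl-4,6-dimethoxyphenyl)ethan-1-one | CCCCCCCCCCCCCCCCCCCCCCc1cc(OC)cc(OC)c1C(C)=O | intermediate
12 | 2-docosyl-4,6-dimethoxyphenyl acetate | CCCCCCCCCCCCCCCCCCCCCCc1cc(OC)cc(OC)c1OC(C)=O | intermediate
13 | 2-docosyl-4,6-dimethoxyphenol | CCCCCCCCCCCCCCCCCCCCCCc1cc(OC)cc(OC)c1O | intermediate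
14 | 2-docosyl-6-methoxycyclohexa-2,5-diene-1,4-dione | CCCCCCCCCCCCCCCCCCCCCCC1=CC(=O)C=C(OC)C1=O | intermediate
15 | 1-docosyl-3-methoxy-7-oxabicyclo[4.1.0]hept-3-ene-2,5-dione (racemic, cis-fused, one enantiomer drawn) | CCCCCCCCCCCCCCCCCCCCCC[C@@]12O[C@@H]1C(=O)C=C(OC)C2=O | intermediate
16 | 3-docosyl-2-hydroxy-5-methoxycyclohexa-2,5-diene-1,4-dione (achiral) | CCCCCCCCCCCCCCCCCCCCCCC1=C(O)C(=O)C=C(OC)C1=O | target

**Step count**

Total steps: 9. Longest linear sequence: 8 steps (steps 2–9, from 1-bromodocosane); step 1 joins at step 4.

**Steps most likely to fail**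

Step 4. The conjugated diene has to be generated in the same flask at high temperature. The ynone may be lost by propargyl–allenyl isomerisation or oligomerisation, and the bis(enol ether) by aromatisation, before the cycloaddition takes place, and some regiochemical leakage is possible. The fallback sets out from 8 and replaces the in situ conjugation by a preformed kinetic silyl dienol ether. Commercial 3-methoxycyclohex-2-en-1-one (COC1=CC(=O)CCC1) is deprotonated at C6 with LDA in THF at −78 °C and silylated with TMSCl to give 1-methoxy-3-(trimethylsilyloxy)cyclohexa-1,3-diene F1. This more reactive diene should add to 8 in toluene at 80–110 °C to give 1-[3-docosyl-1-methoxy-5-(trimethylsilyloxy)bicyclo[2.2.2]octa-2,5-dien-2-yl]ethan-1-one F2, which at 160–180 °C should lose ethylene to give 1-[2-docosyl-6-methoxy-4-(trimethylsilyloxy)phenyl]ethan-1-one F3. Dilute HCl in THF should cleave the silyl ether to 1-(2-docosyl-4-hydroxy-6-methoxyphenyl)ethan-1-one F4. Methylation of the unhindered para hydroxyl with MeI and K2CO3 in acetone comes back to the route at 11.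

Step 8. The peroxide anion may attack the methoxy-bearing double bond or displace methoxide at C5 by addition–elimination, and the base may degrade the quinone. The fallback sets out from 14 and introduces the C2 oxygen under acid by Thiele–Winter acetoxylation (Ac2O, cat. H2SO4, rt). Acetate should add at C2 for the same electronic reason and give 3-docosyl-5-methoxybenzene-1,2,4-triyl triacetate F5. Acid-catalysed methanolysis (HCl, MeOH–THF) should give 3-docosyl-5-methoxybenzene-1,2,4-triol F6, which air should oxidise during work-up. The fallback comes back to the route at 16 and bypasses 15.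

Step 7. One-electron oxidation of the electron-rich phenol may lead to oxidative coupling of phenoxyl radicals, ring nitration, over-oxidation, or loss of the ortho methoxy group toward an ortho-quinone. The fallback sets out from 13 and uses a two-electron iodine(III) oxidation in methanol (PhI(OAc)2, MeOH, 0 °C), in which methanol adds para to give the isolable quinone monoketal 2-docosyl-4,4,6-trimethoxycyclohexa-2,5-dien-1-one F7. Mild aqueous acid (oxalic acid, THF–H2O) should hydrolyse the ketal and come back to the route at 14.

**Further compounds**

F1 | step 4 | 1-methoxy-3-(trimethylsilyloxy)cyclohexa-1,3-diene | COC1=CC(O[Si](C)(C)C)=CCC1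
F2 | step 4 | 1-[3-docosyl-1-methoxy-5-(trimethylsilyloxy)bicyclo[2.2.2]octa-2,5-dien-2-yl]ethan-1-one (racemic, one enantiomer drawn) | CO[C@]12CC[C@H](C(CCCCCCCCCCCCCCCCCCCCCC)=C1C(C)=O)C(O[Si](C)(C)C)=C2
F3 | step 4 | 1-[2-docosyl-6-methoxy-4-(trimethylsilyloxy)phenyl]ethan-1-one | CCCCCCCCCCCCCCCCCCCCCCc1cc(O[Si](C)(C)C)cc(OC)c1C(C)=O
F4 | step 4 | 1-(2-docosyl-4-hydroxy-6-methoxyphenyl)ethan-1-one | CCCCCCCCCCCCCCCCCCCCCCc1cc(O)cc(OC)c1C(C)=O
F5 | step 8 | 3-docosyl-5-methoxybenzene-1,2,4-triyl triacetate | CCCCCCCCCCCCCCCCCCCCCCc1c(OC(C)=O)c(OC(C)=O)cc(OC)c1OC(C)=O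
F6 | step 8 | 3-docosyl-5-methoxybenzene-1,2,4-triol | CCCCCCCCCCCCCCCCCCCCCCc1c(O)c(O)cc(OC)c1O
F7 | step 7 | 2-docosyl-4,4,6-trimethoxycyclohexa-2,5-dien-1-one | CCCCCCCCCCCCCCCCCCCCCCC1=CC(OC)(OC)C=C(OC)C1=O
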